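## Structural features

The target is a diester in which two identical (4R,4aS,6R,7S,7aR)-2,4,7-trimethyloctahydro-1H-cyclopenta[c]pyridin-6-yl units are bound through their C6 oxygens to the two carboxyl groups of (2E,6E)-2,6-dimethylocta-2,6-dienedioic acid. Each amine unit is a cis-fused bicycle: an N-methylpiperidine (C1, N2, C3, C4, C4a, C7a) shares the C4a–C7a bond with a cyclopentane (C4a, C5, C6, C7, C7a). Each unit has five contiguous stereocentres in the order C4–C4a–C7a–C7–C6. H4, H4a, H7a, the C7 methyl group and the C6 oxygen all lie on one face, and the C4 methyl group lies on the other. The diacid linker is unsymmetrical (one carboxyl on the methyl-bearing alkene carbon, the other on an alkene CH), but since both alcohols are the same its ends need not be told apart. The fragile parts are the two conjugated trisubstituted E-enoates (E/Z isomerisation, conjugate addition, reduction by hydride or hydrogen), the basic and oxidisable tertiary amines, and the esters on hindered secondary carbons. The real difficulty is the relative and absolute configuration of the five contiguous centres, especially that the C7 methyl and C6 oxygen sit on the same face as the ring-fusion hydrogens. The key step uses the fact that C1, N2, C3, C4, C4a and C7a can be raised to a pyridone ring fused at C4a–C7a: the diyne then supplies C1, C7a, C7, C6, C5, C4a and C4, methyl isocyanate supplies N2 and C3, and the flat pyridone lets one hydrogenation place H4, H4a and H7a together.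

## Logic of the disconnections

Atom labels are those of the bicyclic half (C1, N2, C3, C4, C4a, C5, C6, C7, C7a).

27 ⇒ two equivalents of 19 + 24. Both C6–O bonds are cut, each to be formed with inversion. The sensitive dienoate is thereby attached last and the problem is halved into one amino alcohol and one diacid. Hydride reduction of a C6 ketone is expected to give the 6S alcohol, so an inverting esterification fits the available epimer. The forward step must achieve two clean SN2 displacements at a hindered secondary carbon without elimination and in the presence of tertiary amines.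

24 ⇒ 22 ⇒ 21 ⇒ 20 (through 23). No carbon–carbon bond is cut; only the oxidation level at the two terminal carbons changes. This traces the whole linker, with both E alkenes in place, to one cheap terpene ester. The forward steps must oxidise only the E-methyl group of the terminal alkene and must not isomerise either alkene.

19 ⇒ 18. The C3–H2 and C6–H bonds are traced back to a lactam carbonyl and a ketone. The lactam is the form in which the ring is made; the ketone allows C7 to be corrected and C6 to be reset. One reagent removes both. Hydride must reach C6 from the face of H7a, and C7 must not enolise before the ketone is reduced.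

18 ⇒ 17 ⇒ 16 ⇒ 15. The C7 configuration is traced to its epimer, the ketone to the alcohol, and the alcohol to its silyl ether. This accepts that C6 and C7 enter with the wrong configuration, because in 15 they are what control the other three centres. The forward sequence relies on 18 being the more stable C7 epimer and on C4, which is α only to the lactam, staying untouched.

15 ⇒ 14. Four C–H bonds (at C1, C7a, C4a and C4) are removed to reach the flat pyridone. Three stereocentres (C4, C4a, C7a) become one question of face selectivity, answered by the C6 and C7 substituents. The forward step must saturate a pyridone completely, including the tetrasubstituted C4=C4a bond, from a single face.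

14 ⇒ 12 + 13. The bonds C4a–C7a, C3–C4 and N2–C1 are cut, which opens both rings at once. The bicycle is reduced to an acyclic diyne with two stereocentres and a one-carbon, one-nitrogen partner. The forward step must join the carbon of 13 to C4 and its nitrogen to C1, and must tolerate a terminal alkyne.

12 ⇒ 11 ⇒ 10. Only the C1–Si and O–Si bonds change. C1 is kept silylated until just before the cycloaddition. This is a deliberate change of design: a free alkyne C–H at C1 would exchange with the acetylide needed below, and the small early intermediates would be volatile. The oxygen is silylated with a bulky group because its later role is steric.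

10 ⇒ 8 + 9. The C5–C4a bond (sp3–sp) is cut. A terminal epoxide opens reliably at its CH2 carbon, so the C6–O bond and its configuration are carried through. The demand is a nucleophile that is not consumed by proton transfer, which the C1 silyl group secures.

8 ⇒ 6 ⇒ 5 (through 7). The epoxide C5–O bond is traced to a primary sulfonate and then to a 1,2-diol and its mono-silyl ether. This costs no stereocentre, since ring closure occurs at the primary carbon. Sulfonylation must be selective for the primary hydroxyl.

5 ⇒ 2 + 3 (through 4), and 2 ⇒ 1. The C6–C7 bond is cut; both stereocentres arise in this one bond formation. The absolute configuration comes from 1 and the anti relationship from the cyclic transition state. The forward step needs high anti selectivity with an unbranched aldehyde and faithful transfer of chirality from the propargylic carbon.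

## Other disconnections considered

Alternative 1: The cut is C1–C7a, closing the piperidine onto a preformed cyclopentenone. In the forward step a visible-light photoredox catalyst oxidises the N-(trimethylsilyl)methyl amine of A1; loss of the silyl group gives the nucleophilic C1 radical, which adds 6-exo-trig to C7a, and the resulting C7 radical is reduced and protonated to give A2.
- In its favour: the conditions are mild and redox-neutral, the tether from C4a forces the cis ring fusion, and protonation should place the C7 methyl trans to C1, which is the target configuration.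
- Against it here: the single stereocentre of A1 (C4a, γ to the enone carbonyl) must be made enantiopure and is open to racemisation through the dienolate. C4 is still unset and would need hydrogenation of the exocyclic alkene next to an allylic amine, which can isomerise to the enamine.
- Comparison: on structure it forms one ring, one bond and two stereocentres, against two rings and three bonds in the chosen plan. On mechanism it is a radical–polar crossover of a precedented type, as is the organometallic cycloaddition. It is the better of the two in reaching the C7 configuration directly and in avoiding hydrogenation of a heteroaromatic ring. It is the equal of the chosen plan in its endgame (ketone reduction, inversion at C6). The steps after its key step are fewer, but the longer access to A1 would probably cancel that.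

Alternative 2: The cuts are C7–CH3 and C7a–C1, a vicinal difunctionalisation of the enone A3. In the forward step a methyl cuprate adds to C7 anti to the C6 silyloxy group, the enolate is held as its silyl enol ether, and the N-acyliminium ion released from A4 by a Lewis acid alkylates C7a trans to the new methyl group, giving A5.
- In its favour: A3 is a purchasable enantiopure building block. C6, C7 and C7a are fixed in two operations with predictable trans,trans relationships, which is exactly the 6S,7S,7aR pattern needed before inversion at C6, and C1 and N2 arrive with it.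
- Against it here: no ring is formed. C3, C4 and the bonds C4–C4a and C3–N2 must follow by olefination of the hindered C4a ketone, lactamisation and hydrogenation. The face at which C4a is then hydrogenated is not secured, and A5 and its enolate precursors are β-silyloxy carbonyl compounds prone to elimination.
- Comparison: on mechanism its key step is polar, stoichiometric and very well precedented, and in reliability it is the equal or the better of the nickel step. On step economy it is probably the better, since A5 is two steps from a commercial compound. The chosen plan is stronger in setting C4, C4a and C7a in one operation under substrate control and in having no elimination-prone intermediate.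

Alternative 3: The cuts are C7–C7a and C4a–C5, annulating the cyclopentane onto a six-membered aza-enone. In the forward step zerovalent palladium ionises A7 to the palladium–trimethylenemethane zwitterion; its methyl-bearing terminus adds to C7a of A6 and the enolate closes on the π-allyl unit at C4a–C5, giving A8.
- In its favour: it is a convergent, catalytic union of two small achiral partners. The cyclopentane arrives cis-fused with the C7 methyl in place, the C6 methylidene is a masked ketone, the C4 ketone is a handle for the C4 methyl, and the carbamate is a latent N-methyl group.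
- Against it here: the cycloaddition is stepwise, so the C7/C7a relationship and the regiochemistry of the unsymmetrical donor are not secured by the substrate. The absolute configuration would depend on a chiral ligand with an acceptor of this kind. Two carbonyl-level positions (C4 and C6) must later be told apart and processed in the right order.
- Comparison: it is the better in convergence, and the equal or better in obtaining C7 without an epimerisation step if the diastereoselectivity holds. It is weaker in that three stereocentres (C4a, C7, C7a) depend on catalyst control alone. It is not shorter after its key step (methylenation, hydrogenation, ozonolysis, two reductions, inversion).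

Key step: step 8

Assumption: the allenylindium addition of step 2 is taken to follow its usual course (anti SN2′ at the mesylate, syn SE2′ at the aldehyde, hence net inversion at the former carbinol carbon), which makes the S enantiomer of 1 the correct one; if the sense were opposite, the R enantiomer would be used and nothing else would change.

## Route

Step 1
Reactants: 1 (2S)-4-(trimethylsilyl)but-3-yn-2-ol
Product: 2 (2S)-4-(trimethylsilyl)but-3-yn-2-yl methanesulfonate
Conditions: MsCl, Et3N, CH2Cl2, −78 to 0 °C
Reagents that add atoms: methanesulfonyl chloride, CS(=O)(=O)Cl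
Why: Standard O-sulfonylation; the C–O bond is not touched, so the S configuration is retained, and the mesylate is used without purification.

Step 2
Reactants: 2 (2S)-4-(trimethylsilyl)but-3-yn-2-yl methanesulfonate; 3 2-(tert-butyldimethylsilyloxy)acetaldehyde
Product: 5 (2R,3R)-1-(tert-butyldimethylsilyloxy)-3-methyl-5-(trimethylsilyl)pent-4-yn-2-ol, via allenylindium reagent 4 (not isolated)
Conditions: Pd(OAc)2 (5 mol %), PPh3 (5 mol %), InI, THF–HMPA (3:1), rt
Reagents that add atoms: none
Why: Zerovalent palladium formed in situ displaces the mesylate in an anti SN2′ sense, InI transmetalates the allenylpalladium to 4, and 4 adds to the aldehyde through a closed six-membered SE2′ transition state (allenylmetal propargylation). The axial chirality of 4 sets the methyl-bearing carbon (future C7, 3R in 5) by net inversion of the carbinol carbon of 2, and the chair-like transition state with the aldehyde substituent turned away from the allene methyl gives the anti alcohol (2R, future C6).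

Step 3
Reactants: 5 (2R,3R)-1-(tert-butyldimethylsilyloxy)-3-methyl-5-(trimethylsilyl)pent-4-yn-2-ol
Product: 6 (2R,3R)-3-methyl-5-(trimethylsilyl)pent-4-yne-1,2-diol
Conditions: camphorsulfonic acid (cat.), MeOH, 0 °C to rt
Reagents that add atoms: none
Why: Acid-catalysed methanolysis cleaves the primary silyl ether; the alkynyl C–Si bond is stable to acid, which is why acid and not fluoride is used here.

Step 4
Reactants: 6 (2R,3R)-3-methyl-5-(trimethylsilyl)pent-4-yne-1,2-diol
Product: 8 trimethyl{(3R)-3-[(2R)-oxiran-2-yl]but-1-yn-1-yl}silane, via primary sulfonate 7 (not isolated)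
Conditions: NaH (3 equiv), 1-(2,4,6-triisopropylbenzenesulfonyl)imidazole, THF, 0 °C to rt
Reagents that add atoms: none
Why: One-pot epoxide formation from a 1,2-diol: the bulky arenesulfonyl imidazole sulfonylates the primary alkoxide selectively and the secondary alkoxide displaces the sulfonate (intramolecular Williamson reaction), so the secondary C–O bond and its configuration are retained.

Step 5
Reactants: 8 trimethyl{(3R)-3-[(2R)-oxiran-2-yl]but-1-yn-1-yl}silane; 9 prop-1-yn-1-yllithium
Product: 10 (3R,4S)-3-methyl-1-(trimethylsilyl)octa-1,6-diyn-4-ol
Conditions: BF3·OEt2, THF, −78 °C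
Reagents that add atoms: none
Why: Lewis-acid-assisted SN2 opening of a terminal epoxide by a lithium acetylide at the unsubstituted carbon; no stereocentre is touched, and with C1 silylated there is no acidic alkyne proton to quench or exchange with the nucleophile.

Step 6
Reactants: 10 (3R,4S)-3-methyl-1-(trimethylsilyl)octa-1,6-diyn-4-ol
Product: 11 tert-butyldimethyl{[(3R,4S)-3-methyl-1-(trimethylsilyl)octa-1,6-diyn-4-yl]oxy}silane
Conditions: TBSOTf, 2,6-lutidine, CH2Cl2, −78 to 0 °C
Reagents that add atoms: tert-butyldimethylsilyl trifluoromethanesulfonate, CC(C)(C)[Si](C)(C)OS(=O)(=O)C(F)(F)F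
Why: Silyl triflate/lutidine silylation of a hindered secondary alcohol; the bulky silyl ether is the group that will shield one face in step 9.

Step 7
Reactants: 11 tert-butyldimethyl{[(3R,4S)-3-methyl-1-(trimethylsilyl)octa-1,6-diyn-4-yl]oxy}silane
Product: 12 (3R,4S)-4-(tert-butyldimethylsilyloxy)-3-methylocta-1,6-diyne
Conditions: K2CO3 (cat.), MeOH, rt
Reagents that add atoms: none
Why: Mild base-catalysed methanolysis cleaves only the alkynyl C–Si bond; the secondary silyl ether and both stereocentres are inert under these conditions.

Step 8
Reactants: 12 (3R,4S)-4-(tert-butyldimethylsilyloxy)-3-methylocta-1,6-diyne; 13 methyl isocyanate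
Product: 14 (6S,7R)-6-(tert-butyldimethylsilyloxy)-2,4,7-trimethyl-2,5,6,7-tetrahydro-3H-cyclopenta[c]pyridin-3-one
Conditions: Ni(cod)2 (5 mol %), SIPr (1,3-bis(2,6-diisopropylphenyl)imidazolidin-2-ylidene, 10 mol %), 13 (1.5 equiv), toluene, rt, sealed vessel, slow addition of 12
Reagents that add atoms: none
Why: The zerovalent nickel–carbene complex should couple the methyl-substituted alkyne oxidatively with the C=N bond of 13 to an azanickelacyclopentenone (C3–C4 bond, nitrogen on nickel), the tethered terminal alkyne then inserts into the Ni–C bond (C4a–C7a bond), and C–N reductive elimination from the seven-membered nickelacycle forms N2–C1 and releases the catalyst. The closest known reaction type is the nickel/N-heterocyclic carbene catalysed [2+2+2] cycloaddition of 1,6-diynes with isocyanates to ring-fused 2-pyridones, which runs at room temperature. The cyclopentane closes by intramolecular migratory insertion across the three-atom tether C5–C6–C7, the only ring size a 1,6-diyne can give, and the pyridone closes by the final reductive elimination. No stereocentre is formed; C6 and C7 are sp3 spectators under neutral, base-free conditions and are carried through unchanged. The selectivity needed is regiochemical, carbonyl carbon to C4 and nitrogen to C1: the bulky carbene ligand keeps the larger alkyne substituent (methyl against hydrogen) away from nickel in the first metallacycle, which places it next to the carbonyl, and the unhindered terminal alkyne is the better partner for the insertion. The second need is chemoselectivity against homo-oligomerisation of the alkyne, met by adding 12 slowly to the catalyst and an excess of 13. The silyl ether is inert, and nothing in 12 other than the two alkynes binds nickel strongly.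

Step 9
Reactants: 14 (6S,7R)-6-(tert-butyldimethylsilyloxy)-2,4,7-trimethyl-2,5,6,7-tetrahydro-3H-cyclopenta[c]pyridin-3-one
Product: 15 (4R,4aR,6S,7R,7aR)-6-(tert-butyldimethylsilyloxy)-2,4,7-trimethyloctahydro-3H-cyclopenta[c]pyridin-3-one
Conditions: H2 (50 bar), PtO2, AcOH, rt
Reagents that add atoms: none
Why: Heterogeneous hydrogenation of a 2-pyridone to the 2-piperidinone; the ring should adsorb on the face opposite to the C7 methyl and C6 silyloxy groups, so that H4, H4a and H7a are delivered syn to one another from that face, giving the cis ring fusion and the 4R centre. The lactam carbonyl and the silyl ether are not reduced.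

Step 10
Reactants: 15 (4R,4aR,6S,7R,7aR)-6-(tert-butyldimethylsilyloxy)-2,4,7-trimethyloctahydro-3H-cyclopenta[c]pyridin-3-one
Product: 16 (4R,4aR,6S,7R,7aR)-6-hydroxy-2,4,7-trimethyloctahydro-3H-cyclopenta[c]pyridin-3-one
Conditions: Bu4NF, THF, rt
Reagents that add atoms: none
Why: Fluoride cleavage of the secondary silyl ether, whose steering role ended with step 9; the lactam is inert.

Step 11
Reactants: 16 (4R,4aR,6S,7R,7aR)-6-hydroxy-2,4,7-trimethyloctahydro-3H-cyclopenta[c]pyridin-3-one
Product: 17 (4R,4aR,7R,7aR)-2,4,7-trimethylhexahydro-1H-cyclopenta[c]pyridine-3,6(2H,4H)-dione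
Conditions: Dess–Martin periodinane, NaHCO3, CH2Cl2, 0 °C to rt
Reagents that add atoms: none
Why: Dess–Martin oxidation of a secondary alcohol to the ketone under buffered, near-neutral conditions; C6 is erased on purpose so that C7 becomes enolisable.

Step 12
Reactants: 17 (4R,4aR,7R,7aR)-2,4,7-trimethylhexahydro-1H-cyclopenta[c]pyridine-3,6(2H,4H)-dione
Product: 18 (4R,4aR,7S,7aR)-2,4,7-trimethylhexahydro-1H-cyclopenta[c]pyridine-3,6(2H,4H)-dione
Conditions: DBU (0.5 equiv), CH2Cl2, rt
Reagents that add atoms: none
Why: Base-mediated equilibration through the C6–C7 enolate; the methyl group should move from the concave face, where it is cis to C1, to the convex face, giving the more stable 2,3-trans cyclopentanone, which is the 7S configuration of the target. C4 is α only to the lactam carbonyl and is not deprotonated by an amidine base.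

Step 13
Reactants: 18 (4R,4aR,7S,7aR)-2,4,7-trimethylhexahydro-1H-cyclopenta[c]pyridine-3,6(2H,4H)-dione
Product: 19 (4R,4aS,6S,7S,7aR)-2,4,7-trimethyloctahydro-1H-cyclopenta[c]pyridin-6-ol
Conditions: LiAlH4, THF, −78 °C, then reflux
Reagents that add atoms: none
Why: LiAlH4 reduces the ketone at low temperature and the tertiary lactam on heating; hydride should reach C6 from the convex face (that of H4a and H7a), placing the hydroxyl trans to the C7 methyl (6S), the epimer needed for inversion in step 17. Reducing the ketone before warming prevents enolisation at C7.

Step 14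
Reactants: 20 geranyl acetate
Product: 21 (2E,6E)-8-hydroxy-3,7-dimethylocta-2,6-dien-1-yl acetate
Conditions: SeO2 (cat.), t-BuOOH, salicylic acid (cat.), CH2Cl2, rt
Reagents that add atoms: tert-butyl hydroperoxide, CC(C)(C)OO (terminal oxidant; the oxygen is passed on by catalytic selenium dioxide, O=[Se]=O)
Why: Selenium dioxide allylic oxidation (ene reaction, then [2,3]-sigmatropic shift) attacks the E-methyl group of the electron-richer terminal alkene and gives the E allylic alcohol; the alkene next to the acetate is deactivated. Any enal formed by over-oxidation is also a precursor of 24.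

Step 15
Reactants: 21 (2E,6E)-8-hydroxy-3,7-dimethylocta-2,6-dien-1-yl acetate
Product: 22 (2E,6E)-2,6-dimethylocta-2,6-diene-1,8-diol
Conditions: K2CO3 (cat.), MeOH, rt
Reagents that add atoms: none
Why: Base-catalysed transesterification removes the acetate without touching the alkenes.

Step 16
Reactants: 22 (2E,6E)-2,6-dimethylocta-2,6-diene-1,8-diol
Product: 24 (2E,6E)-2,6-dimethylocta-2,6-dienedioic acid, via dialdehyde 23 (not isolated)
Conditions: TEMPO (cat.), PhI(OAc)2, CH2Cl2, rt; then NaClO2, NaH2PO4, 2-methylbut-2-ene, t-BuOH–H2O, 0 °C to rt
Reagents that add atoms: sodium chlorite, [Na+].[O-]Cl=O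
Why: Oxoammonium (TEMPO) oxidation should take both allylic alcohols to the dialdehyde without E/Z isomerisation, and chlorite with a hypochlorite scavenger (Pinnick oxidation) converts both enals into acids with the alkenes intact.

Step 17
Reactants: 19 (4R,4aS,6S,7S,7aR)-2,4,7-trimethyloctahydro-1H-cyclopenta[c]pyridin-6-ol (2.2 equiv); 24 (2E,6E)-2,6-dimethylocta-2,6-dienedioic acid
Product: 27 bis[(4R,4aS,6R,7S,7aR)-2,4,7-trimethyloctahydro-1H-cyclopenta[c]pyridin-6-yl] (2E,6E)-2,6-dimethylocta-2,6-dienedioate (target), via C8-monoester 25 (not isolated), via C1-monoester 26 (not isolated)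
Conditions: PPh3, diisopropyl azodicarboxylate, THF, 0 °C to rt
Reagents that add atoms: none
Why: Mitsunobu esterification: each C6 hydroxyl is activated as its alkoxyphosphonium ion and displaced by a carboxylate of 24 with inversion, turning 6S into the 6R esters of the target. The conjugated acids are acidic enough as pronucleophiles, tertiary amines are tolerated, and the basic product can be separated from phosphine oxide and hydrazide by acid–base extraction.

## Compound list

1 | (2S)-4-(trimethylsilyl)but-3-yn-2-ol | C[C@H](O)C#C[Si](C)(C)C | starting material
2 | (2S)-4-(trimethylsilyl)but-3-yn-2-yl methanesulfonate | C[C@H](OS(C)(=O)=O)C#C[Si](C)(C)C | intermediate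
3 | 2-(tert-butyldimethylsilyloxy)acetaldehyde | CC(C)(C)[Si](C)(C)OCC=O | starting material
4 | (aR)-iodo(methanesulfonato)[1-(trimethylsilyl)buta-1,2-dien-1-yl]indium (axial configuration given in the name only) | CC=C=C([Si](C)(C)C)[In](I)OS(C)(=O)=O | intermediate
5 | (2R,3R)-1-(tert-butyldimethylsilyloxy)-3-methyl-5-(trimethylsilyl)pent-4-yn-2-ol | CC(C)(C)[Si](C)(C)OC[C@H](O)[C@H](C)C#C[Si](C)(C)C | intermediate
6 | (2R,3R)-3-methyl-5-(trimethylsilyl)pent-4-yne-1,2-diol | OC[C@H](O)[C@H](C)C#C[Si](C)(C)C | intermediate
7 | (2R,3R)-2-hydroxy-3-methyl-5-(trimethylsilyl)pent-4-yn-1-yl 2,4,6-triisopropylbenzenesulfonate | CC(C)c1cc(C(C)C)c(S(=O)(=O)OC[C@H](O)[C@H](C)C#C[Si](C)(C)C)c(C(C)C)c1 | intermediate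
8 | trimethyl{(3R)-3-[(2R)-oxiran-2-yl]but-1-yn-1-yl}silane | C1O[C@@H]1[C@H](C)C#C[Si](C)(C)C | intermediate
9 | prop-1-yn-1-yllithium | [Li]C#CC | starting material
10 | (3R,4S)-3-methyl-1-(trimethylsilyl)octa-1,6-diyn-4-ol | CC#CC[C@H](O)[C@H](C)C#C[Si](C)(C)C | intermediate
11 | tert-butyldimethyl{[(3R,4S)-3-methyl-1-(trimethylsilyl)octa-1,6-diyn-4-yl]oxy}silane | CC#CC[C@H](O[Si](C)(C)C(C)(C)C)[C@H](C)C#C[Si](C)(C)C | intermediate
12 | (3R,4S)-4-(tert-butyldimethylsilyloxy)-3-methylocta-1,6-diyne | CC#CC[C@H](O[Si](C)(C)C(C)(C)C)[C@H](C)C#C | intermediate
13 | methyl isocyanate | CN=C=O | starting material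
14 | (6S,7R)-6-(tert-butyldimethylsilyloxy)-2,4,7-trimethyl-2,5,6,7-tetrahydro-3H-cyclopenta[c]pyridin-3-one | CC(C)(C)[Si](C)(C)O[C@H]1CC2=C(C)C(=O)N(C)C=C2[C@H]1C | intermediate
15 | (4R,4aR,6S,7R,7aR)-6-(tert-butyldimethylsilyloxy)-2,4,7-trimethyloctahydro-3H-cyclopenta[c]pyridin-3-one | CC(C)(C)[Si](C)(C)O[C@H]1C[C@@H]2[C@@H](CN(C)C(=O)[C@@H]2C)[C@H]1C | intermediate
16 | (4R,4aR,6S,7R,7aR)-6-hydroxy-2,4,7-trimethyloctahydro-3H-cyclopenta[c]pyridin-3-one | O[C@H]1C[C@@H]2[C@@H](CN(C)C(=O)[C@@H]2C)[C@H]1C | intermediate
17 | (4R,4aR,7R,7aR)-2,4,7-trimethylhexahydro-1H-cyclopenta[c]pyridine-3,6(2H,4H)-dione | O=C1C[C@@H]2[C@@H](CN(C)C(=O)[C@@H]2C)[C@H]1C | intermediate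
18 | (4R,4aR,7S,7aR)-2,4,7-trimethylhexahydro-1H-cyclopenta[c]pyridine-3,6(2H,4H)-dione | O=C1C[C@@H]2[C@@H](CN(C)C(=O)[C@@H]2C)[C@@H]1C | intermediate
19 | (4R,4aS,6S,7S,7aR)-2,4,7-trimethyloctahydro-1H-cyclopenta[c]pyridin-6-ol | O[C@H]1C[C@@H]2[C@@H](CN(C)C[C@@H]2C)[C@@H]1C | intermediate
20 | geranyl acetate, (2E)-3,7-dimethylocta-2,6-dien-1-yl acetate | CC(=O)OC/C=C(\C)CCC=C(C)C | starting material
21 | (2E,6E)-8-hydroxy-3,7-dimethylocta-2,6-dien-1-yl acetate | CC(=O)OC/C=C(\C)CC/C=C(\C)CO | intermediate
22 | (2E,6E)-2,6-dimethylocta-2,6-diene-1,8-diol | OC/C=C(\C)CC/C=C(\C)CO | intermediate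
23 | (2E,6E)-2,6-dimethylocta-2,6-dienedial | O=C/C=C(\C)CC/C=C(\C)C=O | intermediate
24 | (2E,6E)-2,6-dimethylocta-2,6-dienedioic acid | OC(=O)/C=C(\C)CC/C=C(\C)C(=O)O | intermediate
25 | (2E,6E)-2,6-dimethyl-8-oxo-8-{[(4R,4aS,6R,7S,7aR)-2,4,7-trimethyloctahydro-1H-cyclopenta[c]pyridin-6-yl]oxy}octa-2,6-dienoic acid | C/C(=C\C(=O)O[C@@H]1C[C@@H]2[C@@H](CN(C)C[C@@H]2C)[C@@H]1C)CC/C=C(\C)C(=O)O | intermediate
26 | (2E,6E)-3,7-dimethyl-8-oxo-8-{[(4R,4aS,6R,7S,7aR)-2,4,7-trimethyloctahydro-1H-cyclopenta[c]pyridin-6-yl]oxy}octa-2,6-dienoic acid | C/C(=C\C(=O)O)CC/C=C(\C)C(=O)O[C@@H]1C[C@@H]2[C@@H](CN(C)C[C@@H]2C)[C@@H]1C | intermediate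
27 | bis[(4R,4aS,6R,7S,7aR)-2,4,7-trimethyloctahydro-1H-cyclopenta[c]pyridin-6-yl] (2E,6E)-2,6-dimethylocta-2,6-dienedioate | C/C(=C\C(=O)O[C@@H]1C[C@@H]2[C@@H](CN(C)C[C@@H]2C)[C@@H]1C)CC/C=C(\C)C(=O)O[C@@H]1C[C@@H]2[C@@H](CN(C)C[C@@H]2C)[C@@H]1C | target

## Step count and least certain steps

Total: 17 steps. Longest linear sequence: 14 steps (steps 1 to 13, then step 17); the diacid branch is steps 14 to 16.

Step 8 (key step). The most likely failures are the isocyanate adding in the reversed sense (its carbon to C1), because hydrogen and methyl differ little in size, and nickel-mediated oligomerisation of the terminal alkyne competing with the cycloaddition.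
Fallback: the cycloaddition would be moved one step earlier, to the C-silylated diyne 11, and run with a catalyst of a different mechanistic class, [Rh(cod)2]BF4 with racemic BINAP in 1,2-dichloroethane. Such monovalent rhodium catalysts are expected to couple the two alkynes first to a rhodacyclopentadiene, after which the isocyanate carbon bonds to the less hindered end. With silicon on C1 that end is the methyl-bearing C4, so nitrogen should close on C1 and give the 1-trimethylsilyl pyridone F1. Fluoride (Bu4NF, THF) should remove the ring silyl group, whose carbanion is stabilised beside nitrogen, together with the silyl ether, giving the hydroxy pyridone F2. Resilylation (TBSCl, imidazole, DMF) returns to 14. Without a terminal alkyne the oligomerisation path is closed, and the regiochemistry rests on a silyl/methyl difference instead of a hydrogen/methyl one.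

Step 9. The risks are incomplete saturation of the tetrasubstituted C4=C4a bond, partial delivery of hydrogen to the wrong face, migration of the C1=C7a bond toward C7 (which would erase C7), and acid loss of the silyl ether before reduction is complete. Wrong-face material converges after steps 11 and 12 on the enantiomer of 18, so diastereomers must be separated at 15.
Fallback: the ring would be saturated at the pyridinium level instead of the pyridone level. From 14, oxalyl chloride (CH2Cl2, 0 °C) should give the 3-chloropyridinium chloride F3. Hydrogenation (H2, PtO2, NaOAc, MeOH) should remove the chlorine and reduce the cation, since pyridinium salts are reduced far more readily than pyridones, to the all-cis N-methylpiperidine silyl ether F4 under the same facial control. Desilylation (Bu4NF) gives the amino alcohol F5, Swern oxidation the amino ketone F6, DBU its C7 epimer F7, and NaBH4 (MeOH, −40 °C) the alcohol 19, where the route is rejoined. Steps 10 to 13 are thereby replaced.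

Step 13. The risk is hydride attack on the C6 ketone from the concave face to a significant extent, giving the 6R epimer mixed with 19 as polar amino alcohols that are hard to separate, or enolisation at C7 if ketone survives to higher temperature.
Fallback: the two reductions would be separated. From 18, NaBH4 in MeOH at −40 °C should reduce only the ketone and give the neutral hydroxy lactam F8, which can be freed of any C6 epimer by chromatography; the unwanted epimer is returned to 18 by Dess–Martin oxidation. LiAlH4 in refluxing THF then reduces the lactam of F8 and arrives at 19.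

Step 17. The risks are elimination from the activated C6 alkoxyphosphonium ion toward C5 or C7, and stalling after the first esterification because the mono-esters 25 and 26 are zwitterions of poor solubility.
Fallback: inversion would be separated from acylation. From 19, a Mitsunobu reaction with 4-nitrobenzoic acid, a stronger and monofunctional acid (PPh3, diisopropyl azodicarboxylate, toluene), should give the inverted 4-nitrobenzoate F9. Methanolysis (K2CO3, MeOH) gives the 6R alcohol F10. Carbodiimide coupling of two equivalents of F10 with 24 (N-(3-dimethylaminopropyl)-N′-ethylcarbodiimide hydrochloride, DMAP, CH2Cl2), which proceeds with retention at C6, arrives at 27.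

## Further compounds

F1 | step 8 | (6S,7R)-6-(tert-butyldimethylsilyloxy)-2,4,7-trimethyl-1-(trimethylsilyl)-2,5,6,7-tetrahydro-3H-cyclopenta[c]pyridin-3-one | CC(C)(C)[Si](C)(C)O[C@H]1CC2=C(C)C(=O)N(C)C([Si](C)(C)C)=C2[C@H]1C
F2 | step 8 | (6S,7R)-6-hydroxy-2,4,7-trimethyl-2,5,6,7-tetrahydro-3H-cyclopenta[c]pyridin-3-one | O[C@H]1CC2=C(C)C(=O)N(C)C=C2[C@H]1C
F3 | step 9 | (6S,7R)-6-(tert-butyldimethylsilyloxy)-3-chloro-2,4,7-trimethyl-6,7-dihydro-5H-cyclopenta[c]pyridin-2-ium chloride | CC(C)(C)[Si](C)(C)O[C@H]1CC2=C(C)C(Cl)=[N+](C)C=C2[C@H]1C.[Cl-]
F4 | step 9 | (4R,4aS,6S,7R,7aR)-6-(tert-butyldimethylsilyloxy)-2,4,7-trimethyloctahydro-1H-cyclopenta[c]pyridine | CC(C)(C)[Si](C)(C)O[C@H]1C[C@@H]2[C@@H](CN(C)C[C@@H]2C)[C@H]1C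
F5 | step 9 | (4R,4aS,6S,7R,7aR)-2,4,7-trimethyloctahydro-1H-cyclopenta[c]pyridin-6-ol | O[C@H]1C[C@@H]2[C@@H](CN(C)C[C@@H]2C)[C@H]1C
F6 | step 9 | (4R,4aS,7R,7aR)-2,4,7-trimethyloctahydro-6H-cyclopenta[c]pyridin-6-one | O=C1C[C@@H]2[C@@H](CN(C)C[C@@H]2C)[C@H]1C
F7 | step 9 | (4R,4aS,7S,7aR)-2,4,7-trimethyloctahydro-6H-cyclopenta[c]pyridin-6-one | O=C1C[C@@H]2[C@@H](CN(C)C[C@@H]2C)[C@@H]1C
F8 | step 13 | (4R,4aR,6S,7S,7aR)-6-hydroxy-2,4,7-trimethyloctahydro-3H-cyclopenta[c]pyridin-3-one | O[C@H]1C[C@@H]2[C@@H](CN(C)C(=O)[C@@H]2C)[C@@H]1C
F9 | step 17 | (4R,4aS,6R,7S,7aR)-2,4,7-trimethyloctahydro-1H-cyclopenta[c]pyridin-6-yl 4-nitrobenzoate | O=C(O[C@@H]1C[C@@H]2[C@@H](CN(C)C[C@@H]2C)[C@@H]1C)c1ccc(cc1)[N+](=O)[O-]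
F10 | step 17 | (4R,4aS,6R,7S,7aR)-2,4,7-trimethyloctahydro-1H-cyclopenta[c]pyridin-6-ol | O[C@@H]1C[C@@H]2[C@@H](CN(C)C[C@@H]2C)[C@@H]1C
A1 | alternative 1 | (4R)-2-methyl-4-(3-{methyl[(trimethylsilyl)methyl]amino}prop-1-en-2-yl)cyclopent-2-en-1-one | O=C1C[C@@H](C(=C)CN(C)C[Si](C)(C)C)C=C1C
A2 | alternative 1 | (4aR,7S,7aR)-2,7-dimethyl-4-methylideneoctahydro-6H-cyclopenta[c]pyridin-6-one | O=C1C[C@@H]2[C@@H](CN(C)CC2=C)[C@@H]1C
A3 | alternative 2 | (4S)-4-(tert-butyldimethylsilyloxy)cyclopent-2-en-1-one | CC(C)(C)[Si](C)(C)O[C@H]1CC(=O)C=C1
A4 | alternative 2 | tert-butyl (methoxymethyl)(methyl)carbamate | COCN(C)C(=O)OC(C)(C)C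
A5 | alternative 2 | tert-butyl {[(1R,2S,3S)-3-(tert-butyldimethylsilyloxy)-2-methyl-5-oxocyclopentyl]methyl}(methyl)carbamate | CC(C)(C)[Si](C)(C)O[C@H]1CC(=O)[C@@H](CN(C)C(=O)OC(C)(C)C)[C@@H]1C
A6 | alternative 3 | methyl 3-oxo-3,6-dihydropyridine-1(2H)-carboxylate | COC(=O)N1CC=CC(=O)C1
A7 | alternative 3 | 3-[(trimethylsilyl)methyl]but-3-en-2-yl acetate | CC(OC(C)=O)C(=C)C[Si](C)(C)C
A8 | alternative 3 | methyl (4aR,7S,7aS)-7-methyl-6-methylidene-4-oxooctahydro-2H-cyclopenta[c]pyridine-2-carboxylate | C=C1C[C@@H]2[C@@H](CN(C(=O)OC)CC2=O)[C@@H]1C
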